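## Retrosynthetic overview

1. Feature: C1 of ring B is a diarylmethine held between C8a of ring A and a symmetric 4-hydroxy-3,5-dimethoxyphenyl ring, and its neighbour C2 carries C9. If C1 becomes the exocyclic carbon of a para-quinone methide (no E/Z isomers) and C9 becomes an aldehyde, C1 is an acceptor and C2 an enamine donor.
2. Key disconnection C1–C2: an amine-catalysed intramolecular 1,6-addition closes ring B and sets C1 and C2 against C3. Ring B is the only ring built; ring A comes from vanillin and the pendant ring from syringaldehyde.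
3. The quinone methide is released by fluoride-triggered 1,6-elimination of a 4-silyloxybenzhydryl acetate, made from a ring-A aryllithium (at C8a) and O-TBS-syringaldehyde. An aryllithium tolerates neither a lactone nor an aldehyde, so C9 travels as a terminal alkene and is unveiled by Lemieux–Johnson cleavage.
4. C3 is set first, by Evans alkylation of the (R)-4-benzyl-N-(pent-4-enoyl)oxazolidinone enolate with 6-bromo-O-benzylvanillyl bromide.
5. After ring closure: reduction at C9, desilylation at C9', peracetylation, hydrogenolysis at O7 and selective aminolysis of the aryl acetate.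

Key step: step 13

Remark on numbering: the tetralin numbering of the target (C1 diarylmethine, C2/C9, C3/C9', C4, C4a–C8a, OMe on C6, O on C7) is used for all intermediates.

Assumption: the benzhydrylic carbon C1 is carried as an epimer mixture until it becomes sp2. The sense of induction of the oxazolidinone and of the prolinol catalyst is assigned from their standard shielding models.

## Route

Step 1
Reactants: 1 vanillin
Product: 2 4-(benzyloxy)-3-methoxybenzaldehyde
Conditions: BnBr, K2CO3, DMF, rt
Reagents that add atoms: benzyl bromide, BrCc1ccccc1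
Why: Williamson ether synthesis on the only acidic OH masks O7 until the penultimate stage and removes the phenol's ortho-directing effect before the bromination.

Step 2
Reactants: 2 4-(benzyloxy)-3-methoxybenzaldehyde
Product: 3 4-(benzyloxy)-2-bromo-5-methoxybenzaldehyde
Conditions: Br2, NaOAc, AcOH, rt
Reagents that add atoms: bromine, BrBr
Why: Electrophilic aromatic bromination of a 3,4-dialkoxybenzaldehyde goes para to the methoxy group, the position that becomes C8a, and the acetate buffer takes up HBr so that the benzyl ether is kept.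

Step 3
Reactants: 3 4-(benzyloxy)-2-bromo-5-methoxybenzaldehyde
Product: 4 [4-(benzyloxy)-2-bromo-5-methoxyphenyl]methanol
Conditions: NaBH4, MeOH/THF, 0 °C
Reagents that add atoms: none
Why: Borohydride reduction of the aldehyde leaves the aryl bromide and both ethers untouched.

Step 4
Reactants: 4 [4-(benzyloxy)-2-bromo-5-methoxyphenyl]methanol
Product: 5 1-(benzyloxy)-5-bromo-4-(bromomethyl)-2-methoxybenzene
Conditions: PBr3, CH2Cl2, 0 °C
Reagents that add atoms: phosphorus tribromide, BrP(Br)Br
Why: PBr3 bromination (bromide displaces the phosphite ester of a benzylic alcohol) is fast at 0 °C, and the ortho bromine tempers the lability of the alkoxybenzyl bromide.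

Step 5
Reactants: 6 (R)-4-benzyloxazolidin-2-one; 7 pent-4-enoyl chloride
Product: 9 (R)-4-benzyl-3-(pent-4-enoyl)oxazolidin-2-one, via N-lithio oxazolidinone 8 (not isolated)
Conditions: n-BuLi, THF, −78 °C; then 7, −78 → 0 °C
Reagents that add atoms: none
Why: N-acylation of the lithiated carbamate with an acid chloride is the standard loading of an Evans auxiliary and does not touch its stereocentre.

Step 6
Reactants: 9 (R)-4-benzyl-3-(pent-4-enoyl)oxazolidin-2-one; 5 1-(benzyloxy)-5-bromo-4-(bromomethyl)-2-methoxybenzene
Product: 11 (R)-4-benzyl-3-[(S)-2-{[4-(benzyloxy)-2-bromo-5-methoxyphenyl]methyl}pent-4-enoyl]oxazolidin-2-one, via sodium Z-enolate 10 (not isolated)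
Conditions: NaHMDS, THF, −78 °C; then 5, −78 → −30 °C
Reagents that add atoms: none
Why: In this Evans asymmetric alkylation the chelated Z-enolate is shielded on one face by the C4 benzyl group of the (R)-auxiliary, so the benzylic bromide enters from the other face and sets C3 (S descriptor here, the spatial arrangement of 3R in the target).

Step 7
Reactants: 11 alkylated imide
Product: 12 (S)-2-{[4-(benzyloxy)-2-bromo-5-methoxyphenyl]methyl}pent-4-en-1-ol
Conditions: LiBH4, MeOH (1 equiv), Et2O, 0 °C
Reagents that add atoms: none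
Why: Reductive removal of the auxiliary attacks the more electrophilic exocyclic imide carbonyl and gives the C9' alcohol without enolisation at C3, while the alkene and aryl bromide are inert.

Step 8
Reactants: 12 (S)-2-{[4-(benzyloxy)-2-bromo-5-methoxyphenyl]methyl}pent-4-en-1-ol
Product: 13 (S)-{2-{[4-(benzyloxy)-2-bromo-5-methoxyphenyl]methyl}pent-4-enyloxy}(tert-butyl)dimethylsilane
Conditions: TBSCl, imidazole, CH2Cl2, rt
Reagents that add atoms: tert-butyldimethylsilyl chloride, CC(C)(C)[Si](C)(C)Cl
Why: Imidazole-promoted silylation of a primary alcohol removes the last acidic proton before the lithiation.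

Step 9
Reactants: 14 syringaldehyde
Product: 15 4-[(tert-butyldimethylsilyl)oxy]-3,5-dimethoxybenzaldehyde
Conditions: TBSCl, imidazole, DMF, rt
Reagents that add atoms: tert-butyldimethylsilyl chloride, CC(C)(C)[Si](C)(C)Cl
Why: Silylation of the phenol makes the aldehyde compatible with an aryllithium and installs the fluoride-sensitive trigger for the later 1,6-elimination.

Step 10
Reactants: 13 aryl bromide TBS ether; 15 O-TBS-syringaldehyde
Product: 18 {5-(benzyloxy)-4-methoxy-2-[(S)-2-(TBSO-methyl)pent-4-enyl]phenyl}[4-(TBSO)-3,5-dimethoxyphenyl]methyl acetate (C1 epimers), via aryllithium 16 (not isolated), via lithium alkoxide 17 (not isolated)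
Conditions: n-BuLi, THF, −78 °C; 15, −78 °C; then Ac2O, −78 → 0 °C
Reagents that add atoms: acetic anhydride, CC(=O)OC(C)=O
Why: Bromine–lithium exchange is fast on a substrate with no electrophilic group, 1,2-addition of the aryllithium to the aldehyde forms C8a–C1, and the alkoxide is acylated in the same flask; the C1 epimer mixture is harmless because C1 is later made planar.

Step 11
Reactants: 18 benzhydryl acetate alkene
Product: 20 {5-(benzyloxy)-4-methoxy-2-[(R)-2-(TBSO-methyl)-4-oxobutyl]phenyl}[4-(TBSO)-3,5-dimethoxyphenyl]methyl acetate (C1 epimers), via vicinal diol 19 (not isolated)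
Conditions: OsO4 (cat.), NaIO4, 2,6-lutidine, dioxane/H2O, rt
Reagents that add atoms: osmium tetroxide (catalytic oxygen carrier), O=[Os](=O)(=O)=O; sodium periodate (terminal oxygen source), [Na+].[O-]I(=O)(=O)=O
Why: Lemieux–Johnson oxidation dihydroxylates the only alkene and cleaves the diol to the C9 aldehyde, while lutidine holds the medium near neutral so that both silyl ethers and the acetate persist (the acetate ionises slowly as long as the pendant ring is O-silylated).

Step 12
Reactants: 20 aldehyde benzhydryl acetate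
Product: 21 4-({5-(benzyloxy)-4-methoxy-2-[(R)-2-(TBSO-methyl)-4-oxobutyl]phenyl}methylidene)-2,6-dimethoxycyclohexa-2,5-dien-1-one
Conditions: TBAF (1.0 equiv), THF, −78 °C; cold pH 7 buffer, extraction, used at once without chromatography
Reagents that add atoms: none
Why: Fluoride cleaves the aryl silyl ether much faster than the primary alkyl one, and the phenolate expels the para-benzhydrylic acetate in a 1,6-elimination, the usual fluoride-triggered entry to quinone methides; both C1 epimers converge on one planar compound, stabilised by the para-methoxy group (C6) of ring A.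

Step 13
Reactants: 21 quinone methide aldehyde
Product: 23 (1S,2R,3R)-7-(benzyloxy)-3-(TBSO-methyl)-1-(4-hydroxy-3,5-dimethoxyphenyl)-6-methoxy-1,2,3,4-tetrahydronaphthalene-2-carbaldehyde, via E-enamine 22 (not isolated)
Conditions: (R)-α,α-diphenylprolinol trimethylsilyl ether (20 mol %), PhCO2H (20 mol %), CH2Cl2 (0.02 M), 0 °C → rt, stirred on until C2 has equilibrated
Reagents that add atoms: none
Why: The secondary amine condenses with the C9 aldehyde of 21 to give the E-enamine 22, whose carbon C2 adds to the exocyclic quinone methide carbon C1; the pendant ring rearomatises to the syringyl phenolate, and proton transfer plus hydrolysis of the C9 iminium ion release 23 and the amine. The closest known reaction types are the amine-catalysed α-alkylation of aldehydes by 1,6-conjugate addition to δ-aryl para-quinone methides and the enamine-catalysed intramolecular Michael cyclisation of formyl-tethered acceptors. Ring B closes in a 6-(enolexo)-exo-trig mode, with both reacting π bonds (C2=C9 and C1=C1′ of the pendant ring) outside the forming ring, which is a favoured trajectory. C2 is controlled by a chair-like transition state that keeps the C3 CH2OTBS arm equatorial and by the CPh2OTMS group of the (R)-catalyst, which by the usual shielding model leaves the same enamine face open (matched pair), and any 2-epimer can still drift to the trans-diequatorial aldehyde through the enamine. C1 is controlled by the same chair, in which the bulky quinoid ring takes the pseudo-equatorial site anti to C9, so that H1, H2 and H3 all end up axial (1,2-trans, 2,3-trans). The step needs facial selectivity at C1, C- over N-attack and intra- over intermolecular reaction: the symmetric pendant ring removes any E/Z question, amine addition at C1 is reversible, the six-membered tether and dilution favour closure, and C1 is the only accessible electrophilic site.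

Step 14
Reactants: 23 tetralin carbaldehyde
Product: 24 (1S,2R,3R)-7-(benzyloxy)-3-(TBSO-methyl)-2-(hydroxymethyl)-1-(4-hydroxy-3,5-dimethoxyphenyl)-6-methoxy-1,2,3,4-tetrahydronaphthalene
Conditions: NaBH4, MeOH, 0 °C
Reagents that add atoms: none
Why: Borohydride reduction of the aldehyde gives the C9 alcohol and removes the acidity of H2, so the C2 configuration is fixed.

Step 15
Reactants: 24 C9 alcohol
Product: 25 (1S,2R,3R)-7-(benzyloxy)-2,3-bis(hydroxymethyl)-1-(4-hydroxy-3,5-dimethoxyphenyl)-6-methoxy-1,2,3,4-tetrahydronaphthalene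
Conditions: TBAF (excess), THF, rt
Reagents that add atoms: none
Why: Fluoride desilylation of the primary TBS ether affects no other group in the molecule.

Step 16
Reactants: 25 diol phenol
Product: 26 triacetate of 25 (C9-OAc, C9'-OAc, syringyl 4'-OAc; 7-OBn; 1S,2R,3R)
Conditions: Ac2O, pyridine, DMAP (cat.), CH2Cl2, rt
Reagents that add atoms: acetic anhydride, CC(=O)OC(C)=O
Why: DMAP-catalysed exhaustive acetylation esterifies both primary alcohols and the hindered phenol, so no selectivity is asked of this step.

Step 17
Reactants: 26 triacetate benzyl ether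
Product: 27 7-hydroxy triacetate (C9-OAc, C9'-OAc, syringyl 4'-OAc; 1S,2R,3R)
Conditions: H2 (1 atm), 10 % Pd/C, EtOAc, rt
Reagents that add atoms: none
Why: Catalytic hydrogenolysis cleaves the benzyl aryl ether, while the acetates and the C–C bonds at the diarylmethine C1 are inert under these conditions.

Step 18
Reactants: 27 7-hydroxy triacetate
Product: 28 target, [(1S,2R,3R)-7-hydroxy-1-(4-hydroxy-3,5-dimethoxyphenyl)-6-methoxy-1,2,3,4-tetrahydronaphthalene-2,3-diyl]dimethanediyl diacetate
Conditions: pyrrolidine (1.5 equiv), CH2Cl2, 0 °C → rt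
Reagents that add atoms: none
Why: Chemoselective aminolysis relies on the phenolate being a far better leaving group than a primary alkoxide, the same rate difference that is used to tell phenolic from aliphatic acetates in acetylated lignins, so only the aryl acetate is removed.

## Compound list

1 | vanillin | COc1cc(C=O)ccc1O | starting material
2 | 4-(benzyloxy)-3-methoxybenzaldehyde | COc1cc(C=O)ccc1OCc1ccccc1 | intermediate
3 | 4-(benzyloxy)-2-bromo-5-methoxybenzaldehyde | COc1cc(C=O)c(Br)cc1OCc1ccccc1 | intermediate
4 | [4-(benzyloxy)-2-bromo-5-methoxyphenyl]methanol | COc1cc(CO)c(Br)cc1OCc1ccccc1 | intermediate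
5 | 1-(benzyloxy)-5-bromo-4-(bromomethyl)-2-methoxybenzene | COc1cc(CBr)c(Br)cc1OCc1ccccc1 | intermediate
6 | (R)-4-benzyloxazolidin-2-one | O=C1N[C@H](Cc2ccccc2)CO1 | starting material
7 | pent-4-enoyl chloride | C=CCCC(=O)Cl | starting material
8 | N-lithio-(R)-4-benzyloxazolidin-2-one (not isolated) | [Li]N1[C@H](Cc2ccccc2)COC1=O | intermediate
9 | (R)-4-benzyl-3-(pent-4-enoyl)oxazolidin-2-one | C=CCCC(=O)N1[C@H](Cc2ccccc2)COC1=O | intermediate
10 | sodium Z-enolate of 9 (not isolated) | C=CC/C=C(\[O-])N1[C@H](Cc2ccccc2)COC1=O.[Na+] | intermediate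
11 | (R)-4-benzyl-3-[(S)-2-{[4-(benzyloxy)-2-bromo-5-methoxyphenyl]methyl}pent-4-enoyl]oxazolidin-2-one | C=CC[C@@H](Cc1cc(OC)c(OCc2ccccc2)cc1Br)C(=O)N1[C@H](Cc2ccccc2)COC1=O | intermediate
12 | (S)-2-{[4-(benzyloxy)-2-bromo-5-methoxyphenyl]methyl}pent-4-en-1-ol | C=CC[C@@H](Cc1cc(OC)c(OCc2ccccc2)cc1Br)CO | intermediate
13 | TBS ether of 12 | C=CC[C@@H](Cc1cc(OC)c(OCc2ccccc2)cc1Br)CO[Si](C)(C)C(C)(C)C | intermediate
14 | syringaldehyde | COc1cc(C=O)cc(OC)c1O | starting material
15 | 4-[(tert-butyldimethylsilyl)oxy]-3,5-dimethoxybenzaldehyde | COc1cc(C=O)cc(OC)c1O[Si](C)(C)C(C)(C)C | intermediate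
16 | aryllithium from 13, Li on C8a (not isolated) | C=CC[C@@H](Cc1cc(OC)c(OCc2ccccc2)cc1[Li])CO[Si](C)(C)C(C)(C)C | intermediate
17 | lithium benzhydryl alkoxide, C1 epimers (not isolated) | C=CC[C@@H](Cc1cc(OC)c(OCc2ccccc2)cc1C([O-])c1cc(OC)c(O[Si](C)(C)C(C)(C)C)c(OC)c1)CO[Si](C)(C)C(C)(C)C.[Li+] | intermediate
18 | benzhydryl acetate with pent-4-enyl side chain, C1 epimers | C=CC[C@@H](Cc1cc(OC)c(OCc2ccccc2)cc1C(OC(C)=O)c1cc(OC)c(O[Si](C)(C)C(C)(C)C)c(OC)c1)CO[Si](C)(C)C(C)(C)C | intermediate
19 | vicinal diol from 18, C3 unchanged, new carbinol and C1 as mixtures (not isolated) | OCC(O)C[C@@H](Cc1cc(OC)c(OCc2ccccc2)cc1C(OC(C)=O)c1cc(OC)c(O[Si](C)(C)C(C)(C)C)c(OC)c1)CO[Si](C)(C)C(C)(C)C | intermediate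
20 | benzhydryl acetate with (R)-2-(TBSO-methyl)-4-oxobutyl side chain, C1 epimers | O=CC[C@@H](Cc1cc(OC)c(OCc2ccccc2)cc1C(OC(C)=O)c1cc(OC)c(O[Si](C)(C)C(C)(C)C)c(OC)c1)CO[Si](C)(C)C(C)(C)C | intermediate
21 | ring-A aryl syringyl para-quinone methide with (R)-3-(TBSO-methyl)butanal chain (key-step precursor) | COc1cc(C[C@@H](CO[Si](C)(C)C(C)(C)C)CC=O)c(C=C2C=C(OC)C(=O)C(OC)=C2)cc1OCc1ccccc1 | intermediate
22 | E-enamine of 21 and (R)-diphenylprolinol TMS ether (not isolated) | COc1cc(C[C@@H](CO[Si](C)(C)C(C)(C)C)/C=C/N2CCC[C@@H]2C(c2ccccc2)(c2ccccc2)O[Si](C)(C)C)c(C=C2C=C(OC)C(=O)C(OC)=C2)cc1OCc1ccccc1 | intermediate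
23 | (1S,2R,3R)-1-syringyl-3-(TBSO-methyl)-7-benzyloxy-6-methoxytetralin-2-carbaldehyde (key-step product) | COc1cc2c(cc1OCc1ccccc1)[C@H](c1cc(OC)c(O)c(OC)c1)[C@@H](C=O)[C@H](CO[Si](C)(C)C(C)(C)C)C2 | intermediate
24 | (1S,2R,3R) C9 alcohol, C9' TBS ether | COc1cc2c(cc1OCc1ccccc1)[C@H](c1cc(OC)c(O)c(OC)c1)[C@@H](CO)[C@H](CO[Si](C)(C)C(C)(C)C)C2 | intermediate
25 | (1S,2R,3R) C9,C9' diol, free syringyl phenol, 7-OBn | COc1cc2c(cc1OCc1ccccc1)[C@H](c1cc(OC)c(O)c(OC)c1)[C@@H](CO)[C@H](CO)C2 | intermediate
26 | (1S,2R,3R) triacetate, 7-OBn | COc1cc2c(cc1OCc1ccccc1)[C@H](c1cc(OC)c(OC(C)=O)c(OC)c1)[C@@H](COC(C)=O)[C@H](COC(C)=O)C2 | intermediate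
27 | (1S,2R,3R) triacetate, 7-OH | COc1cc2c(cc1O)[C@H](c1cc(OC)c(OC(C)=O)c(OC)c1)[C@@H](COC(C)=O)[C@H](COC(C)=O)C2 | intermediate
28 | CNP0265800.1, (1S,2R,3R) 9,9'-diacetate | COc1cc2c(cc1O)[C@H](c1cc(OC)c(O)c(OC)c1)[C@@H](COC(C)=O)[C@H](COC(C)=O)C2 | target

## Step count and risks

Total step count: 18. Longest linear sequence: 16 (vanillin: steps 1–4, 6–8, 10–18).

**Step 13.** Three things may go wrong. Facial discrimination at C1 may be too weak during closure. Reversible capture of the catalyst nitrogen at C1 may starve the enamine cycle. The sterically unshielded dimethoxy quinone methide may oligomerise before it cyclises. The fallback replaces the quinone methide/enamine pair with a cation/enol silane pair and sets out from 20.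
- TBSOTf and Et3N in CH2Cl2 should convert the aldehyde into the tert-butyldimethylsilyl enol ether F1.
- Catalytic TBSOTf at −78 °C should ionise the benzhydryl acetate, and the tethered enol silane should capture the cation (intramolecular Mukaiyama-type SN1 α-alkylation).
- This closes the same C1–C2 bond under substrate control through the equatorial chair and gives the O-silylated tetralin carbaldehyde F2, whose C2 can be equilibrated with DBU.
- NaBH4 gives the bis-silylated C9 alcohol F3, and excess TBAF removes both silyl groups, which brings the material back to the route at 25.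

**Step 12.** The primary silyl ether may be lost alongside the aryl one. The ring may close under base induction before the chiral amine is present. The quinone methide may hydrate or oligomerise during work-up and concentration. The fallback uses no acetate or fluoride trigger and never handles the quinone methide; it sets out from 13 and 15.
- The lithiation and addition are run as in step 10 but quenched with aqueous NH4Cl, which gives the free benzhydrol F4.
- Lemieux–Johnson cleavage gives the hydroxy aldehyde F5.
- TBAF buffered with AcOH at 0 °C removes only the aryl silyl group and gives the 4-hydroxybenzhydrol aldehyde F6.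
- F6 is placed directly under the conditions of step 13. The acid co-catalyst dehydrates it (the known Brønsted-acid generation of para-quinone methides from 4-hydroxybenzyl alcohols), so 21 forms at low stationary concentration and is consumed at once. The route is rejoined at 23.

**Step 18.** The primary acetates may be partly aminolysed, or the doubly ortho-substituted aryl acetate may be cleaved incompletely. The fallback changes the protecting-group plan so that no aryl acetate is ever made, and sets out from 24.
- BnBr and K2CO3 in acetone benzylate only the phenol and give the bis(benzyl ether) F7.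
- TBAF gives the diol F8.
- Ac2O and pyridine give the diacetate F9.
- A double hydrogenolysis (H2, Pd/C, EtOAc) leads directly to 28.

## Further compounds

F1 | step 13 | tert-butyldimethylsilyl enol ether of 20 (E/Z and C1 mixtures) | COc1cc(C[C@@H](CO[Si](C)(C)C(C)(C)C)C=CO[Si](C)(C)C(C)(C)C)c(C(OC(C)=O)c2cc(OC)c(O[Si](C)(C)C(C)(C)C)c(OC)c2)cc1OCc1ccccc1
F2 | step 13 | (1S,2R,3R) 4'-O-TBS ether of 23 | COc1cc2c(cc1OCc1ccccc1)[C@H](c1cc(OC)c(O[Si](C)(C)C(C)(C)C)c(OC)c1)[C@@H](C=O)[C@H](CO[Si](C)(C)C(C)(C)C)C2
F3 | step 13 | (1S,2R,3R) 4'-O-TBS ether of 24 | COc1cc2c(cc1OCc1ccccc1)[C@H](c1cc(OC)c(O[Si](C)(C)C(C)(C)C)c(OC)c1)[C@@H](CO)[C@H](CO[Si](C)(C)C(C)(C)C)C2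
F4 | step 12 | free benzhydrol corresponding to 18 (C1 epimers) | C=CC[C@@H](Cc1cc(OC)c(OCc2ccccc2)cc1C(O)c1cc(OC)c(O[Si](C)(C)C(C)(C)C)c(OC)c1)CO[Si](C)(C)C(C)(C)C
F5 | step 12 | free benzhydrol corresponding to 20 (C1 epimers) | O=CC[C@@H](Cc1cc(OC)c(OCc2ccccc2)cc1C(O)c1cc(OC)c(O[Si](C)(C)C(C)(C)C)c(OC)c1)CO[Si](C)(C)C(C)(C)C
F6 | step 12 | 4-hydroxybenzhydrol aldehyde, formal hydrate of 21 (C1 epimers) | O=CC[C@@H](Cc1cc(OC)c(OCc2ccccc2)cc1C(O)c1cc(OC)c(O)c(OC)c1)CO[Si](C)(C)C(C)(C)C
F7 | step 18 | (1S,2R,3R) 4'-O-benzyl ether of 24 | COc1cc2c(cc1OCc1ccccc1)[C@H](c1cc(OC)c(OCc3ccccc3)c(OC)c1)[C@@H](CO)[C@H](CO[Si](C)(C)C(C)(C)C)C2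
F8 | step 18 | (1S,2R,3R) 4',7-di-O-benzyl diol | COc1cc2c(cc1OCc1ccccc1)[C@H](c1cc(OC)c(OCc3ccccc3)c(OC)c1)[C@@H](CO)[C@H](CO)C2
F9 | step 18 | (1S,2R,3R) 4',7-di-O-benzyl 9,9'-diacetate | COc1cc2c(cc1OCc1ccccc1)[C@H](c1cc(OC)c(OCc3ccccc3)c(OC)c1)[C@@H](COC(C)=O)[C@H](COC(C)=O)C2
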